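The pitfall in the alpha run is to read substrate lost as product made.

- alpha: substrate 0.40 M; coupling partner 0.64 M; capture agent 0.12 M; free catalyst 8.4 mM; run made earlier
- flask: substrate 0.40 M; coupling partner 0.320 M; capture agent 0.120 M; free catalyst 8.4 mM

alpha run (percent of the substrate charged)

| time / min | product / % | substrate / % |
|---|---|---|
| 0.667 | 5.7 | 73.5 |
| 1.33 | 11.5 | 55.9 |
| 2.00 | 22.1 | 44.8 |
| 2.50 | 26.0 | 34.5 |
| 3.00 | 31.8 | 29.4 |

(standard deviation of a reading: 1 percentage point)

- the numbers in the tables scatter by 1 percentage point (one standard deviation)
- no earlier run changes the charge of free catalyst; that part of a forecast is a guess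

- apparent order in free catalyst when 50 % of the substrate are converted (percent change of the rate of making product for one percent more free catalyst charged)

I treat the substrate loss as a pseudo-first-order decay, c_substrate = c_substrate,start · exp(−kt). The last alpha reading gives k = 0.408 min⁻¹, so 50 % conversion falls near 1.70 min. I assume that coupling partner leaves this loss alone, which lets me carry k into the flask, although it holds 0.320 M against 0.64 M in alpha.

Two rates matter at that moment. Substrate leaves at k times 0.200 M, which is 0.0816 M min⁻¹, while product in the alpha run climbs, from first to last reading, at 0.0447 M min⁻¹, slower than the substrate leaves. Their ratio is 54.8 %, and I call it the product share of the substrate flow. If free catalyst raises this flow and also gains ground against the capture agent in the split, the order exceeds one. I commit to that sign and to no figure.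

The forecast says 0.95, within 0.6 to 1.1, on the view of “a saturated catalyst, with the rate set by the amount of active catalyst”. Its central value therefore lies below one, where my sign lies above.

The simulation gives 1.1.

    free catalyst + open intermediate ⇌ catalyst intermediate (K = 93.0 L mol⁻¹, k = 2.10 L mol⁻¹ s⁻¹)
    substrate + free catalyst ⇌ free catalyst + open intermediate (K = 3.10, k = 1.00 L mol⁻¹ s⁻¹)
    open intermediate + capture agent → trapped intermediate (k = 0.290 L mol⁻¹ s⁻¹)
    coupling partner + catalyst intermediate → free catalyst + product (k = 1.30 L mol⁻¹ s⁻¹)

In the flask, 50 % conversion comes at 1.76 min, and the rate of 0.0394 M min⁻¹ makes the product share 48.3 % of my flow. The capture of open intermediate as trapped intermediate is the largest single effect on that rate: without it, the rate is 1.41 times the actual one. This capture is also a part of the reason the order stands above one: without it, the flask gives 1.0 in place of 1.1.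

The readings are simulated with constants of no real substance, noise included.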